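**Retrosynthetic overview**
1. The target comes from the 5,7-di-O-benzyl flavone by O-debenzylation as the last step.
2. Key disconnection C2–C1': 5,7-bis(benzyloxy)chromone plus 1,2,3,4-tetramethoxybenzene, joined by a new Tf2O-driven C–H/C–H coupling. The arene has only one kind of C–H, so regiochemistry is automatic.
3. The chromone (ring C) comes from an o-hydroxyaryl enaminone, made from 2-hydroxy-4,6-bis(benzyloxy)acetophenone and ultimately from phloroacetophenone.
4. 1,2,3,4-Tetramethoxybenzene comes from 2,3,4-trimethoxybenzaldehyde by Dakin oxidation and O-methylation.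
5. Ring order: rings A and B are bought as arenes, the pyranone ring C is closed onto ring A first, and ring B is attached last.

Assumption: the target has no stereocentre and no configurationally stable axis. It is therefore achiral, and "single enantiomer" needs no stereocontrol. The only sp3 stereocentre on the way (C2 of 10, racemic) is erased in the same flask.

**Step 1**
Reactants: 1 2,3,4-trimethoxybenzaldehyde
Product: 3 2,3,4-trimethoxyphenol, via 2,3,4-trimethoxyphenyl formate 2 (not isolated)
Conditions: 30% H2O2 (1.3 equiv), cat. H2SO4, MeOH, rt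
Reagents that add atoms: hydrogen peroxide, OO
Why: Acid-catalysed Dakin (Baeyer–Villiger type) oxidation, in which the electron-rich aryl group migrates to oxygen and the formate 2 is methanolysed in the same pot; no stereocentre is formed.

**Step 2**
Reactants: 3 2,3,4-trimethoxyphenol
Product: 4 1,2,3,4-tetramethoxybenzene
Conditions: MeI (1.5 equiv), K2CO3, acetone, reflux
Reagents that add atoms: iodomethane, CI
Why: Williamson ether synthesis on an unhindered phenoxide is near quantitative and gives a symmetric arene whose two C–H positions are equivalent.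

**Step 3**
Reactants: 5 2,4,6-trihydroxyacetophenone
Product: 6 1-[2,4-bis(benzyloxy)-6-hydroxyphenyl]ethan-1-one
Conditions: BnBr (2.1 equiv), K2CO3 (2.2 equiv), DMF, rt to 50 °C
Reagents that add atoms: benzyl bromide, BrCc1ccccc1
Why: Williamson O-benzylation under chelation control, in which the hydroxyl hydrogen-bonded to the acetyl C=O is the least reactive, so two equivalents of BnBr stop at the dibenzyl ether.

**Step 4**
Reactants: 6 1-[2,4-bis(benzyloxy)-6-hydroxyphenyl]ethan-1-one
Product: 7 (E)-1-[2,4-bis(benzyloxy)-6-hydroxyphenyl]-3-(dimethylamino)prop-2-en-1-one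
Conditions: DMF-DMA (2.5 equiv), toluene, 100 °C
Reagents that add atoms: N,N-dimethylformamide dimethyl acetal, COC(OC)N(C)C
Why: Enaminone formation by condensation of the acetyl CH3 with an amide acetal is driven by loss of two MeOH, gives the thermodynamic E push–pull alkene and leaves the chelated phenol untouched.

**Step 5**
Reactants: 7 (E)-1-[2,4-bis(benzyloxy)-6-hydroxyphenyl]-3-(dimethylamino)prop-2-en-1-one
Product: 8 5,7-bis(benzyloxy)-4H-chromen-4-one
Conditions: conc. HCl, CH2Cl2, 40 °C, 1 h
Reagents that add atoms: none
Why: Acid-promoted intramolecular oxa-Michael addition–elimination (enaminone chromone synthesis), in which the ortho-OH closes the six-membered ring on the protonated enaminone, Me2NH leaves, and benzyl ethers tolerate the brief HCl exposure.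

**Step 6**
Reactants: 8 5,7-bis(benzyloxy)-4H-chromen-4-one; 4 1,2,3,4-tetramethoxybenzene
Product: 11 5,7-bis(benzyloxy)-2-(2,3,4,5-tetramethoxyphenyl)-4H-chromen-4-one, via 4-triflyloxychromenylium triflate 9 (not isolated), via 2-aryl-2H-chromen-4-yl triflate 10 (not isolated)
Conditions: Tf2O (1.15 equiv), 2,6-di-tert-butyl-4-methylpyridine (1.3 equiv), CH2Cl2, −78 °C, slow addition of 8, to −30 °C; then 4 (1.5 equiv), −30 °C to rt; then DBU (3 equiv), rt to 40 °C
Reagents that add atoms: none
Why: Proposed new method: a metal-free dehydrogenative C2–H arylation of a chromone in which Tf2O is both activator and internal oxidant – O-triflation of the vinylogous-ester carbonyl of 8 gives the strongly electrophilic benzopyrylium 9 (the OTf group offsets the 5,7-donors, C4 is shielded by the peri 5-OBn and C2 is open), the single type of C–H in 4 (ortho and para to OMe) attacks C2 in a Friedel–Crafts step while the hindered pyridine takes the proton to give racemic enol triflate 10, and DBU then removes the benzylic, allylic, α-oxy C2–H with vinylogous 1,4-expulsion of triflinate from oxygen (S(VI) to S(IV); the O–S bond stands perpendicular to the π plane and overlaps with the developing carbanion, whereas C–O cleavage is orthogonal), which restores the 4-pyranone, erases the stereocentre and makes the C–C bond formation irreversible; the closest known reaction types are Tf2O activation of pyridines followed by addition of electron-rich arenes or phosphines and base-induced loss of triflinate from nitrogen, carbon-nucleophile additions to 4-silyloxybenzopyrylium salts, and sulfinate elimination from α-sulfonyloxy ketones to give 1,2-diketones.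

**Step 7**
Reactants: 11 5,7-bis(benzyloxy)-2-(2,3,4,5-tetramethoxyphenyl)-4H-chromen-4-one
Product: 12 5,7-dihydroxy-2-(2,3,4,5-tetramethoxyphenyl)-4H-chromen-4-one (5,7-dihydroxy-2',3',4',5'-tetramethoxyflavone)
Conditions: H2 (1 atm), 10% Pd/C, EtOAc/MeOH, rt
Reagents that add atoms: none
Why: Catalytic hydrogenolysis of the benzylic C–O bonds is much faster than reduction of the flavone C2=C3 bond at 1 atm, and aryl methyl ethers are inert, so only the two benzyl groups are lost.

**Compound list**
1 | 2,3,4-trimethoxybenzaldehyde | COc1ccc(C=O)c(OC)c1OC | starting material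
2 | 2,3,4-trimethoxyphenyl formate | COc1ccc(OC=O)c(OC)c1OC | intermediate
3 | 2,3,4-trimethoxyphenol | COc1ccc(O)c(OC)c1OC | intermediate
4 | 1,2,3,4-tetramethoxybenzene | COc1ccc(OC)c(OC)c1OC | intermediate
5 | 2,4,6-trihydroxyacetophenone | CC(=O)c1c(O)cc(O)cc1O | starting material
6 | 1-[2,4-bis(benzyloxy)-6-hydroxyphenyl]ethan-1-one | CC(=O)c1c(O)cc(OCc2ccccc2)cc1OCc1ccccc1 | intermediate
7 | (E)-1-[2,4-bis(benzyloxy)-6-hydroxyphenyl]-3-(dimethylamino)prop-2-en-1-one | CN(C)/C=C/C(=O)c1c(O)cc(OCc2ccccc2)cc1OCc1ccccc1 | intermediate
8 | 5,7-bis(benzyloxy)-4H-chromen-4-one | O=c1ccoc2cc(OCc3ccccc3)cc(OCc3ccccc3)c12 | intermediate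
9 | 5,7-bis(benzyloxy)-4-(trifluoromethylsulfonyloxy)chromenylium trifluoromethanesulfonate | O=S(=O)(Oc1cc[o+]c2cc(OCc3ccccc3)cc(OCc3ccccc3)c12)C(F)(F)F.[O-]S(=O)(=O)C(F)(F)F | intermediate
10 | rac-5,7-bis(benzyloxy)-2-(2,3,4,5-tetramethoxyphenyl)-2H-chromen-4-yl trifluoromethanesulfonate | COc1cc(C2C=C(OS(=O)(=O)C(F)(F)F)c3c(OCc4ccccc4)cc(OCc4ccccc4)cc3O2)c(OC)c(OC)c1OC | intermediate
11 | 5,7-bis(benzyloxy)-2-(2,3,4,5-tetramethoxyphenyl)-4H-chromen-4-one | COc1cc(-c2cc(=O)c3c(OCc4ccccc4)cc(OCc4ccccc4)cc3o2)c(OC)c(OC)c1OC | intermediate
12 | 5,7-dihydroxy-2-(2,3,4,5-tetramethoxyphenyl)-4H-chromen-4-one | COc1cc(-c2cc(=O)c3c(O)cc(O)cc3o2)c(OC)c(OC)c1OC | target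

**Total step count:** 7. **Longest linear sequence:** 5 (steps 3, 4, 5, 6 and 7, from 5).

**Three steps most likely to fail**

**Step 6 (the proposed new step).**
- Risks: 4 may be too weak a nucleophile for the donor-stabilised cation 9. Attack may occur at C4 with loss of triflate. The sequence may stall at 10 if triflinate is not expelled.
- The fallback uses known chemistry, sets out from 4 and 6, and comes back at 11.
- Vilsmeier–Haack formylation of 4 (POCl3, DMF, 80 °C) gives 2,3,4,5-tetramethoxybenzaldehyde F1.
- Claisen–Schmidt condensation of F1 with 6 (KOH, EtOH, rt) gives (E)-1-[2,4-bis(benzyloxy)-6-hydroxyphenyl]-3-(2,3,4,5-tetramethoxyphenyl)prop-2-en-1-one F2.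
- Oxidative cyclisation of this 2'-hydroxychalcone (cat. I2, DMSO, 120 °C) gives 11.
- Ring C is then built around a preformed C2–aryl bond, so compounds 7 and 8 are bypassed.

**Step 3 (selective dibenzylation).**
- Risks: mixtures of mono-, di- and tri-ethers, and C-benzylation of the phloroglucinol nucleus.
- The fallback sets out from 5 and comes back at 6 by over-protection followed by directed deprotection.
- Exhaustive benzylation (BnBr 3.5 equiv, K2CO3, DMF, 80 °C) gives 1-[2,4,6-tris(benzyloxy)phenyl]ethan-1-one F3.
- Chelation-directed removal of one benzyl group ortho to the carbonyl (MgBr2·OEt2, toluene/Et2O, reflux) gives 6.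

**Step 7 (hydrogenolysis).**
- Risks: partial over-reduction of C2=C3 to the flavanone, or catalyst poisoning by traces of sulfur species from step 6.
- The fallback sets out from 11 and comes back at 12 by a non-reductive Lewis-acid benzyl transfer.
- Conditions are BCl3 (4 equiv) and pentamethylbenzene (6 equiv) in CH2Cl2 at −78 °C. Boron activates the benzyl ethers and the arene traps the benzyl cation.
- Aryl methyl ethers survive at this temperature. This fallback makes no new compound (F0).

**Further compounds**
F1 | step 6 | 2,3,4,5-tetramethoxybenzaldehyde | COc1cc(C=O)c(OC)c(OC)c1OC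
F2 | step 6 | (E)-1-[2,4-bis(benzyloxy)-6-hydroxyphenyl]-3-(2,3,4,5-tetramethoxyphenyl)prop-2-en-1-one | COc1cc(/C=C/C(=O)c2c(O)cc(OCc3ccccc3)cc2OCc2ccccc2)c(OC)c(OC)c1OC
F3 | step 3 | 1-[2,4,6-tris(benzyloxy)phenyl]ethan-1-one | CC(=O)c1c(OCc2ccccc2)cc(OCc2ccccc2)cc1OCc1ccccc1
F0 | step 7 | none | none
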